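C2–aryl numbering used throughout: tetrahydrofuran ring O1–C2(guaiacyl)–C3(C9H2OH)–C4(C7'H2-veratryl)–C5.

1. The route rests on the chain C9–C3–C4–C5, a 2,3-disubstituted butane-1,4-diol that is a butenolide in reduced form; C2 (on C3) and C7' (on C4) are trans on that lactone and become 3,4-cis in the ring O1/C2/C3/C4/C5.
2. O1–C2 is disconnected first: benzylic SN1 cycloetherification of a triol (C5–OH onto C2), which gives 2,3-trans from either carbinol epimer.
3. C9 and C5 go back to the carbonyl and acetal carbons of a 5-menthyloxy lactone; C7' goes back to a dithiane carbon.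
4. C4–C7' and C2–C3 are cut together: lithiated veratraldehyde dithiane, (5R)-5-(l-menthyloxy)furan-2(5H)-one and O-benzylvanillin are joined in one pot.
5. Ring order: the butenolide ring (from furfural) serves as the stereochemical template and is opened by hydride; the tetrahydrofuran, the only non-aromatic ring of the target, is closed in the last step.

Key step: step 4

Remark on the chemistry: the aldol step is expected to give both epimers at the carbinol carbon (target C2). The (S) epimer is drawn and both are carried on together, because this centre is ionised and reset in step 7.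

Step 1
Reactants: 1 veratraldehyde
Product: 2 2-(3,4-dimethoxyphenyl)-1,3-dithiane
Conditions: HS(CH2)3SH, BF3·OEt2 (cat.), CH2Cl2, 0 °C → rt
Reagents that add atoms: propane-1,3-dithiol, SCCCS
Why: Lewis-acid-catalysed dithioacetalisation of an aromatic aldehyde is a standard reaction and turns C7' into an acyl-anion equivalent.

Step 2
Reactants: 3 furfural
Product: 4 5-hydroxyfuran-2(5H)-one (racemic hemiacetal)
Conditions: O2, methylene blue (cat.), hν (visible), MeOH, rt
Reagents that add atoms: dioxygen, O=O
Why: Dye-sensitised singlet-oxygen [4+2] cycloaddition to the furan followed by fragmentation in methanol, with the formyl carbon lost as methyl formate, is the established photo-oxygenation of furfural to the hydroxybutenolide.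

Step 3
Reactants: 4 5-hydroxyfuran-2(5H)-one; 5 (−)-menthol
Product: 6 (5R)-5-(l-menthyloxy)furan-2(5H)-one
Conditions: camphorsulfonic acid (cat.), neat, 100 °C; crystallisation from petroleum ether, mother liquor re-equilibrated with acid and recycled
Reagents that add atoms: none
Why: Acid-catalysed acetalisation of the cyclic hemiacetal gives both C5 epimers, which interconvert under acid, so crystallisation should drain the mixture into the less soluble (5R) epimer (crystallisation-induced asymmetric transformation), the menthyl stereocentres coming from the chiral pool.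

Step 4
Reactants: 2 2-(3,4-dimethoxyphenyl)-1,3-dithiane; 6 (5R)-5-(l-menthyloxy)furan-2(5H)-one; 7 O-benzylvanillin
Product: 10 trans,trans aldol adduct lactone (3S,4R,5R; carbinol epimers), via 2-lithiodithiane 8 (not isolated), via lithium enolate 9 (not isolated)
Conditions: n-BuLi, THF, −78 °C; then 6, −78 °C; then 7, −78 °C; sat. aq NH4Cl, −78 °C
Reagents that add atoms: none
Why: Deprotonation of 2 by n-BuLi gives the sulfur- and aryl-stabilised carbanion 8, which adds 1,4 to butenolide 6 (bond C4–C7') to give lithium enolate 9, and 9 is intercepted by aldehyde 7 in an aldol addition (bond C2–C3) before any proton source is present. The closest known reaction type is the tandem conjugate addition of lithiated 2-aryl-1,3-dithianes to 5-alkoxyfuran-2(5H)-ones with electrophilic trapping of the enolate. No ring is closed; two skeletal bonds and three stereocentres are formed. The lactone C4 centre is controlled by the C5 acetal centre, whose bulky menthyloxy group shields one face so that 8 enters anti to it, and the lactone C3 centre is controlled by C4, the aldehyde approaching anti to the quaternary dithianyl group, which gives the 3,4-trans-4,5-trans lactone; the carbinol centre (target C2) is not controlled and need not be. The step needs 1,4- over 1,2-addition and complete trans,trans diastereoselectivity: the soft, hindered anion in THF at −78 °C favours conjugate addition, and the single (5R) acetal configuration translates into the (3R,4R) configuration of target C3 and C4. Quenching at −78 °C should prevent retro-aldol and epimerisation at the alpha carbon.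

Step 5
Reactants: 10 trans,trans aldol adduct lactone
Product: 11 (3S,4R,5R)-4-(3,4-dimethoxybenzyl)-3-[hydroxy(4-hydroxy-3-methoxyphenyl)methyl]-5-(l-menthyloxy)dihydrofuran-2(3H)-one (carbinol epimers)
Conditions: Raney Ni (W-2, washed neutral, excess), EtOH, reflux
Reagents that add atoms: none
Why: Raney nickel hydrogenolysis cleaves both benzylic C–S bonds (Mozingo desulfurisation) and, in excess at reflux, the aryl benzyl ether as well, while the neutral catalyst should leave the lactone, the acetal, the ring stereocentres and, at limited reaction time, the benzylic carbinol untouched.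

Step 6
Reactants: 11 desulfurised phenolic hydroxy lactone
Product: 12 (2R,3R)-2-(3,4-dimethoxybenzyl)-3-[hydroxy(4-hydroxy-3-methoxyphenyl)methyl]butane-1,4-diol (carbinol epimers)
Conditions: LiAlH4, THF, 0 °C → rt; then H2O, pH 7 buffer
Reagents that add atoms: none
Why: LiAlH4 reduces the lactone carbonyl to C9H2OH and the acetal carbon, released at the aldehyde oxidation level on ring opening, to C5H2OH with loss of menthol, so the acetal lactone is unmasked as the 1,4-diol without touching C3 or C4.

Step 7
Reactants: 12 triol
Product: 13 4'-O-methyllariciresinol, (2S,3R,4R)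
Conditions: camphor-10-sulfonic acid (cat.), CH2Cl2–THF, 0 °C → rt
Reagents that add atoms: none
Why: Acid ionises the electron-rich p-hydroxybenzylic carbinol of either epimer (SN1 cycloetherification), the C5 hydroxyl closes the five-membered ring (the C9 hydroxyl could only give an oxetane), and the aryl group should take the position trans to the C3 hydroxymethyl group, kinetically and by reversible reclosure, so both epimers converge on (2S).

Compound list
1 | veratraldehyde (3,4-dimethoxybenzaldehyde) | COc1ccc(C=O)cc1OC | starting material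
2 | 2-(3,4-dimethoxyphenyl)-1,3-dithiane | COc1ccc(C2SCCCS2)cc1OC | intermediate
3 | furfural | O=Cc1ccco1 | starting material
4 | 5-hydroxyfuran-2(5H)-one (racemic) | OC1OC(=O)C=C1 | intermediate
5 | (−)-menthol, (1R,2S,5R) | CC(C)[C@@H]1CC[C@@H](C)C[C@H]1O | starting material
6 | (5R)-5-{[(1R,2S,5R)-2-isopropyl-5-methylcyclohexyl]oxy}furan-2(5H)-one | CC(C)[C@@H]1CC[C@@H](C)C[C@H]1O[C@@H]1OC(=O)C=C1 | intermediate
7 | O-benzylvanillin (4-benzyloxy-3-methoxybenzaldehyde) | COc1cc(C=O)ccc1OCc1ccccc1 | starting material
8 | 2-lithio-2-(3,4-dimethoxyphenyl)-1,3-dithiane | [Li]C1(c2ccc(OC)c(OC)c2)SCCCS1 | intermediate (not isolated)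
9 | lithium enolate of (4R,5R)-4-[2-(3,4-dimethoxyphenyl)-1,3-dithian-2-yl]-5-(l-menthyloxy)dihydrofuran-2(3H)-one, dithianyl trans to menthyloxy | CC(C)[C@@H]1CC[C@@H](C)C[C@H]1O[C@@H]1OC(O[Li])=C[C@H]1C1(c2ccc(OC)c(OC)c2)SCCCS1 | intermediate (not isolated)
10 | (3S,4R,5R)-3-[(S)-(4-benzyloxy-3-methoxyphenyl)(hydroxy)methyl]-4-[2-(3,4-dimethoxyphenyl)-1,3-dithian-2-yl]-5-(l-menthyloxy)dihydrofuran-2(3H)-one, 3,4-trans-4,5-trans, accompanied by its (R)-carbinol epimer | CC(C)[C@@H]1CC[C@@H](C)C[C@H]1O[C@@H]1OC(=O)[C@H]([C@H](O)c2ccc(OCc3ccccc3)c(OC)c2)[C@H]1C1(c2ccc(OC)c(OC)c2)SCCCS1 | intermediate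
11 | (3S,4R,5R)-4-(3,4-dimethoxybenzyl)-3-[(S)-hydroxy(4-hydroxy-3-methoxyphenyl)methyl]-5-(l-menthyloxy)dihydrofuran-2(3H)-one, accompanied by its carbinol epimer | CC(C)[C@@H]1CC[C@@H](C)C[C@H]1O[C@@H]1OC(=O)[C@H]([C@H](O)c2ccc(O)c(OC)c2)[C@H]1Cc1ccc(OC)c(OC)c1 | intermediate
12 | (2R,3R)-2-(3,4-dimethoxybenzyl)-3-[(S)-hydroxy(4-hydroxy-3-methoxyphenyl)methyl]butane-1,4-diol, accompanied by its carbinol epimer | OC[C@H]([C@H](O)c1ccc(O)c(OC)c1)[C@H](CO)Cc1ccc(OC)c(OC)c1 | intermediate
13 | 4'-O-methyllariciresinol, (2S,3R,4R)-2-(4-hydroxy-3-methoxyphenyl)-4-(3,4-dimethoxybenzyl)-3-(hydroxymethyl)tetrahydrofuran | COc1cc([C@H]2OC[C@H](Cc3ccc(OC)c(OC)c3)[C@@H]2CO)ccc1O | target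

Total step count: 7. Longest linear sequence: 6 steps (furfural 3 → 4 → 6 → 10 → 11 → 12 → 13); the dithiane branch adds one step.

Steps most likely to fail

Step 5. Once the para phenol is freed, the benzylic C2–O bond may be hydrogenolysed further; the benzyl ether may also be cleaved incompletely, or residual base on the nickel may cause retro-aldol. The fallback separates the two reductive events and sets out from 10. Radical-chain desulfurisation with Bu3SnH and AIBN in toluene at reflux should give the benzyl-protected desulfurised lactone F4 with the carbinol and the benzyl ether intact. Hydrogenolysis of the aryl benzyl ether (H2, Pd/C, EtOAc, rt) then returns to the route at 11.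

Step 7. The benzylic cation may be captured by the veratryl ring (Friedel–Crafts closure to an aryltetralin) instead of by the C5 hydroxyl, or the ring may close with incomplete 2,3-trans selectivity. The fallback sets out from 12 and forms O1–C2 oxidatively under non-acidic conditions. Hydrogenolysis of the benzylic hydroxyl (H2, Pd/C, EtOH, cat. AcOH) should give (2R,3R)-2-(3,4-dimethoxybenzyl)-3-(4-hydroxy-3-methoxybenzyl)butane-1,4-diol F5. DDQ in CH2Cl2–dioxane at rt then oxidises the benzylic position para to the free phenol, and the C5 hydroxyl adds intramolecularly to that carbon; this returns to the route at 13.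

Step 4. Interception of enolate 9 by the aldehyde may be incomplete (proton transfer, or reversible aldol next to the quaternary dithianyl carbon), leaving the simple conjugate adduct. The fallback sets out from 2 and 6 and replaces the aldol by an irreversible acylation. The conjugate addition is quenched with NH4Cl to isolate (4R,5R)-4-[2-(3,4-dimethoxyphenyl)-1,3-dithian-2-yl]-5-(l-menthyloxy)dihydrofuran-2(3H)-one F1. LiN(SiMe3)2 in THF at −78 °C regenerates 9, which is C-acylated with 4-benzyloxy-3-methoxybenzoyl chloride F2 (from the commercial acid with (COCl)2 and cat. DMF) to give the (3S,4R,5R)-3-(4-benzyloxy-3-methoxybenzoyl) lactone F3. Reduction of the aryl ketone with NaBH4 in MeOH at 0 °C returns to the route at 10; the carbinol mixture is acceptable.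

Further compounds
F1 | step 4 | (4R,5R)-4-[2-(3,4-dimethoxyphenyl)-1,3-dithian-2-yl]-5-(l-menthyloxy)dihydrofuran-2(3H)-one | CC(C)[C@@H]1CC[C@@H](C)C[C@H]1O[C@@H]1OC(=O)C[C@H]1C1(c2ccc(OC)c(OC)c2)SCCCS1
F2 | step 4 | 4-benzyloxy-3-methoxybenzoyl chloride | COc1cc(C(=O)Cl)ccc1OCc1ccccc1
F3 | step 4 | (3S,4R,5R)-3-(4-benzyloxy-3-methoxybenzoyl)-4-[2-(3,4-dimethoxyphenyl)-1,3-dithian-2-yl]-5-(l-menthyloxy)dihydrofuran-2(3H)-one | CC(C)[C@@H]1CC[C@@H](C)C[C@H]1O[C@@H]1OC(=O)[C@H](C(=O)c2ccc(OCc3ccccc3)c(OC)c2)[C@H]1C1(c2ccc(OC)c(OC)c2)SCCCS1
F4 | step 5 | (3S,4R,5R)-3-[(S)-(4-benzyloxy-3-methoxyphenyl)(hydroxy)methyl]-4-(3,4-dimethoxybenzyl)-5-(l-menthyloxy)dihydrofuran-2(3H)-one (with its carbinol epimer) | CC(C)[C@@H]1CC[C@@H](C)C[C@H]1O[C@@H]1OC(=O)[C@H]([C@H](O)c2ccc(OCc3ccccc3)c(OC)c2)[C@H]1Cc1ccc(OC)c(OC)c1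
F5 | step 7 | (2R,3R)-2-(3,4-dimethoxybenzyl)-3-(4-hydroxy-3-methoxybenzyl)butane-1,4-diol | OC[C@H](Cc1ccc(O)c(OC)c1)[C@H](CO)Cc1ccc(OC)c(OC)c1
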